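**Retrosynthetic overview**
- Feature: the C13–C14 bond at the ring C/D fusion joins two methines. C13 carries C16, the vinylic CH of ring D (a latent aldehyde carbon). C14 carries C15H2, which leads to the acetoxy carbon C17 (a latent ketone). This is an aldehyde α-carbon bonded to an enone β-carbon.
- Key disconnection C13–C14: ring C (C8, C9, C11, C12, C13, C14) closes by amine-catalysed intramolecular Michael addition of a C16 aldehyde on the C9 chain to a butenolidyl (E)-enone on C8.
- After it: ring D (seven-membered, C16=C19) closes by vinylogous aldol condensation of the butenolide γ-CH2 with the C16 aldehyde, followed by C17 ketone reduction and acetylation.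
- Before it: rings A/B with C5, C9, C10 come from (+)-sclareolide; the C9 arm by lactol Wittig homologation; quaternary C8 by radical conjugate addition from the C8–O bond, trans to the axial C10 methyl; the butenolide from tetronic acid by Stille acylation.
- Ring order: A/B (chiral pool), E (attached intact), C, then D.

Key step: step 14

Remark (numbering and one assumption): decalin carbons are C1–C10 with C11–C12–C13–C16 on C9; C14–C15–C17 on C8; butenolide C18 (β, fused), C19 (γ, O-bearing), C20 (α-CH), C21 (C=O). The C16=C19 double bond, given without descriptor, is taken as the only geometry ring D allows (C13 cis to C18). "Decalin core" below means the trans-decalin of sclareolide: 4,4-dimethyl, 5α-H, 9α-H, 10β-CH3.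

**Step 1**
Reactants: 1 (+)-sclareolide
Product: 2 sclareolide lactol (C12 hemiacetal bridging C8α-O, anomer mixture)
Conditions: i-Bu2AlH (1.1 equiv), CH2Cl2, −78 °C; aq. potassium sodium tartrate
Reagents that add atoms: none
Why: Partial reduction of a γ-lactone with i-Bu2AlH at low temperature stops at the aluminium hemiacetal (standard lactone-to-lactol reduction), leaving all stereocentres untouched.

**Step 2**
Reactants: 2 sclareolide lactol
Product: 3 alkenyl dioxolane: decalin core with 8α-OH, 8β-CH3 and a 9β-CH2–CH=CH–CH(OCH2CH2O) chain (C11–C12=C13–C16, E/Z mixture)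
Conditions: (1,3-dioxolan-2-ylmethyl)triphenylphosphonium bromide (2.5 equiv), KOt-Bu (2.5 equiv), THF, 0 → 50 °C
Reagents that add atoms: (1,3-dioxolan-2-ylmethyl)triphenylphosphonium bromide, [Br-].C1COC(O1)C[P+](c1ccccc1)(c1ccccc1)c1ccccc1
Why: Wittig olefination of the lactol through its open hydroxy-aldehyde form adds C13 and the masked C16 aldehyde; the alkene geometry is irrelevant because it is hydrogenated next.

**Step 3**
Reactants: 3 alkenyl dioxolane
Product: 4 hydroxy acetal: decalin core with 8α-OH, 8β-CH3 and a 9β-(CH2)3–CH(OCH2CH2O) chain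
Conditions: H2 (1 atm), Pd/C (10%), EtOAc, trace Et3N, rt
Reagents that add atoms: none
Why: Heterogeneous hydrogenation of a disubstituted alkene; the tertiary alcohol and the acetal are inert under neutral conditions.

**Step 4**
Reactants: 4 hydroxy acetal
Product: 5 methyl oxalate of 4 (8α-O–CO–CO2Me)
Conditions: ClC(O)CO2Me (2 equiv), Et3N, DMAP (cat.), CH2Cl2, 0 °C → rt
Reagents that add atoms: methyl chlorooxoacetate, COC(=O)C(Cl)=O
Why: Acylation of the hindered tertiary alcohol by the very electrophilic oxalyl half chloride under nucleophilic catalysis; the C8–O bond is not touched, so C8 keeps its configuration.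

**Step 5**
Reactants: 5 methyl oxalate
Product: 6 cesium oxalate (8α-O–CO–CO2Cs)
Conditions: CsOH·H2O (1.0 equiv), THF/H2O, rt
Reagents that add atoms: cesium hydroxide, [Cs+].[OH-]
Why: The methyl ester of a mixed oxalate is far more electrophilic than the tert-alkyl ester, so one equivalent of hydroxide should saponify it selectively to the stable cesium half-oxalate.

**Step 6**
Reactants: 6 cesium oxalate
Product: 7 saturated ester: decalin core, C8 bearing β-CH3 and α-CH2CH2CO2Me (C14, C15, C17), with the 9β-(CH2)3–CH(OCH2CH2O) chain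
Conditions: methyl acrylate (3 equiv), Ir[dF(CF3)ppy]2(dtbbpy)PF6 (1 mol%), H2O (10 equiv), DME/DMF 3:1, blue LEDs, 60 °C
Reagents that add atoms: methyl acrylate, C=CC(=O)OC
Why: Photoredox deoxygenative Giese reaction: oxidation of the oxalate by the excited photocatalyst and loss of two CO2 give the tertiary C8 radical, which adds to the acrylate, and the adduct radical is reduced and protonated; the acceptor should approach on the α face (equatorial) because the axial β trajectory is blocked by the syn-axial C10 methyl, as known for trans-decalin tertiary radicals facing a 1,3-related angular methyl, so the new C8–C14 bond takes the place of the former C–O bond.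

**Step 7**
Reactants: 7 saturated ester
Product: 8 α-phenylselanyl ester (PhSe on C15, epimer mixture)
Conditions: LiN(i-Pr)2 (1.2 equiv), THF, −78 °C; PhSeBr, −78 → 0 °C
Reagents that add atoms: phenylselanyl bromide, Br[Se]c1ccccc1
Why: α-Selenenylation of the ester lithium enolate; C15 is the only acidic position and the acetal is inert to base.

**Step 8**
Reactants: 8 α-phenylselanyl ester
Product: 10 methyl (E)-enoate (C8–CH=CH–CO2Me), via selenoxide 9 (not isolated)
Conditions: H2O2 (30% aq.), pyridine, CH2Cl2, 0 °C → rt
Reagents that add atoms: none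
Why: Oxidation to the selenoxide and spontaneous syn-elimination toward the only β-hydrogens (C14H2) should give the (E)-enoate.

**Step 9**
Reactants: 10 methyl (E)-enoate
Product: 11 (E)-enoic acid
Conditions: LiOH·H2O, THF/MeOH/H2O, rt; then 1 M HCl to pH 3–4, 0 °C
Reagents that add atoms: lithium hydroxide, [Li+].[OH-]
Why: Saponification of an unhindered methyl ester; the dioxolane is stable to base and to a brief cold acidification.

**Step 10**
Reactants: 12 tetronic acid
Product: 13 4-bromofuran-2(5H)-one
Conditions: (COBr)2, DMF (cat.), CH2Cl2, 0 °C → rt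
Reagents that add atoms: oxalyl bromide, BrC(=O)C(=O)Br
Why: Vilsmeier-type activation converts the vinylogous acid OH into the vinyl bromide.

**Step 11**
Reactants: 13 4-bromofuran-2(5H)-one
Product: 14 4-(tributylstannyl)furan-2(5H)-one
Conditions: (Bu3Sn)2, Pd(PPh3)4 (3 mol%), THF, reflux
Reagents that add atoms: hexabutylditin, CCCC[Sn](CCCC)(CCCC)[Sn](CCCC)(CCCC)CCCC
Why: Palladium-catalysed stannylation of the vinylogous acyl bromide (oxidative addition, Sn–Sn transmetalation, reductive elimination).

**Step 12**
Reactants: 11 (E)-enoic acid; 14 4-(tributylstannyl)furan-2(5H)-one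
Product: 16 butenolidyl (E)-enone acetal (C8–CH=CH–C(=O)–C18 of the furan-2(5H)-one; C16 still a dioxolane), via acid chloride 15 (not isolated)
Conditions: 1-chloro-N,N,2-trimethylprop-1-en-1-amine, CH2Cl2, 0 °C → rt; then 14, PdCl2(PPh3)2 (5 mol%), CuI (10 mol%), THF, 50 °C
Reagents that add atoms: none
Why: Acid-free acid chloride formation followed by Stille acylation (acyl–palladium formation, transmetalation of the alkenylstannane assisted by CuI, reductive elimination), as established for β-stannyl acrylates; the enone geometry and the acetal are retained.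

**Step 13**
Reactants: 16 butenolidyl (E)-enone acetal
Product: 17 seco-ring-C aldehyde: decalin core with a 9β-(CH2)3–CHO chain (C16 aldehyde) and the 8α butenolidyl (E)-enone, 8β-CH3
Conditions: 1 M aq. HCl, THF, rt
Reagents that add atoms: water, O
Why: Acid-catalysed acetal hydrolysis; the enone and the butenolide are stable to dilute acid.

**Step 14**
Reactants: 17 seco-ring-C aldehyde
Product: 18 tricyclic aldehyde: ring C closed; C13 bears equatorial CHO (H-13 β), C14 bears equatorial CH2–C(=O)–butenolide (H-14 α)
Conditions: (R)-α,α-diphenylprolinol trimethylsilyl ether (20 mol%), PhCO2H (20 mol%), CH2Cl2 (0.05 M), 0 °C → rt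
Reagents that add atoms: none
Why: The secondary amine condenses with the C16 aldehyde to the (E)-enamine, whose C13 attacks C14, the β-carbon of the (E)-enone, through a chair-like transition state, and hydrolysis releases the aldehyde and the catalyst; the closest known reaction type is the amine-catalysed intramolecular Michael addition of ω-formyl enones to trans-2-(2-oxoalkyl)cycloalkanecarbaldehydes. Ring C (C8, C9, C11, C12, C13, C14) closes in the 6-exo-trig mode. Because the C9 chain (β) and the C8 enone arm (α) are both equatorial on the rigid trans-decalin, the new ring can only be a trans-fused chair; C14 is set by the enone arm staying equatorial in that chair (H-14 axial, α), since the axial alternative meets H-9 and H-12 in 1,3-diaxial contacts. C13 is set by attack on the enamine face that places the formyl group equatorial (H-13 axial, β, 13S); the (R)-catalyst is chosen because its diphenyl(silyloxy)methyl group shields the opposite face, and C13 stays correctable by epimerisation to the all-equatorial aldehyde. The step needs attack at C14 rather than at butenolide C20, which ring size secures (C20 would require a ten-membered ring). It also needs the sequence to stop at 18, which the bulky amine secures because it does not readily form the enamine of an α-branched aldehyde.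

**Step 15**
Reactants: 18 tricyclic aldehyde
Product: 21 pentacyclic dienone (ring D closed, C17 ketone, C16=C19 γ-alkylidene butenolide), via silyloxyfuran 19 (not isolated), via silyl ether 20 (not isolated)
Conditions: TBSOTf (1.5 equiv), i-Pr2NEt (2 equiv), CH2Cl2 (0.005 M), −78 → 0 °C; then DBU (3 equiv), 0 °C → rt
Reagents that add atoms: none
Why: Silylation of the acidic butenolide γ-CH2 gives the 2-silyloxyfuran, whose C19 attacks the silyl-activated C16 aldehyde (intramolecular vinylogous Mukaiyama aldol, seven-membered ring from two equatorial arms), and DBU then removes the silanolate by E1cB elimination (the established one-pot route to γ-alkylidene butenolides); the alkene geometry is fixed by ring D, and the Lewis-acidic first stage keeps the aldehyde an electrophile.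

**Step 16**
Reactants: 21 pentacyclic dienone
Product: 22 allylic alcohol (17R; OH on the α face, cis to H-14)
Conditions: (S)-B-methyl oxazaborolidine from α,α-diphenylprolinol (0.5 equiv), catecholborane (1.5 equiv), toluene/CH2Cl2, −78 °C; then MeOH, aq. NaHCO3
Reagents that add atoms: none
Why: Corey–Bakshi–Shibata reduction under reagent control: the ketone binds boron with the larger sp2 carbon C18 turned away from the catalyst and hydride is delivered to the β face, which should give the 17R alcohol (same sense as aryl alkyl ketones with this catalyst); the conjugated ketone is reduced 1,2 and the lactone is untouched at −78 °C.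

**Step 17**
Reactants: 22 allylic alcohol
Product: 23 target acetate CNP0193439.1
Conditions: Ac2O, pyridine, DMAP (cat.), CH2Cl2, 0 °C → rt
Reagents that add atoms: acetic anhydride, CC(=O)OC(C)=O
Why: Standard acylation of a secondary alcohol with retention at C17.

**Compound list**
1 | (+)-sclareolide | O=C1C[C@H]2[C@@](O1)(C)CC[C@H]3C(C)(C)CCC[C@]23C | starting material
2 | sclareolide lactol | OC1C[C@H]2[C@@](O1)(C)CC[C@H]3C(C)(C)CCC[C@]23C | intermediate
3 | alkenyl dioxolane (8α-OH, E/Z) | C1(OCCO1)C=CC[C@H]2[C@@](O)(C)CC[C@H]3C(C)(C)CCC[C@]23C | intermediate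
4 | hydroxy acetal (8α-OH) | C1(OCCO1)CCC[C@H]2[C@@](O)(C)CC[C@H]3C(C)(C)CCC[C@]23C | intermediate
5 | methyl oxalate | C1(OCCO1)CCC[C@H]2[C@@](OC(=O)C(=O)OC)(C)CC[C@H]3C(C)(C)CCC[C@]23C | intermediate
6 | cesium oxalate | C1(OCCO1)CCC[C@H]2[C@@](OC(=O)C(=O)[O-])(C)CC[C@H]3C(C)(C)CCC[C@]23C.[Cs+] | intermediate
7 | saturated ester (C8 α-CH2CH2CO2Me) | C1(OCCO1)CCC[C@H]2[C@@](CCC(=O)OC)(C)CC[C@H]3C(C)(C)CCC[C@]23C | intermediate
8 | α-phenylselanyl ester | C1(OCCO1)CCC[C@H]2[C@@](CC([Se]c4ccccc4)C(=O)OC)(C)CC[C@H]3C(C)(C)CCC[C@]23C | intermediate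
9 | selenoxide (not isolated) | C1(OCCO1)CCC[C@H]2[C@@](CC([Se](=O)c4ccccc4)C(=O)OC)(C)CC[C@H]3C(C)(C)CCC[C@]23C | intermediate
10 | methyl (E)-enoate | C1(OCCO1)CCC[C@H]2[C@@](/C=C/C(=O)OC)(C)CC[C@H]3C(C)(C)CCC[C@]23C | intermediate
11 | (E)-enoic acid | C1(OCCO1)CCC[C@H]2[C@@](/C=C/C(=O)O)(C)CC[C@H]3C(C)(C)CCC[C@]23C | intermediate
12 | tetronic acid | OC1=CC(=O)OC1 | starting material
13 | 4-bromofuran-2(5H)-one | BrC1=CC(=O)OC1 | intermediate
14 | 4-(tributylstannyl)furan-2(5H)-one | CCCC[Sn](CCCC)(CCCC)C1=CC(=O)OC1 | intermediate
15 | (E)-enoyl chloride (not isolated) | C1(OCCO1)CCC[C@H]2[C@@](/C=C/C(=O)Cl)(C)CC[C@H]3C(C)(C)CCC[C@]23C | intermediate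
16 | butenolidyl (E)-enone acetal | C1(OCCO1)CCC[C@H]2[C@@](/C=C/C(=O)C4=CC(=O)OC4)(C)CC[C@H]3C(C)(C)CCC[C@]23C | intermediate
17 | seco-ring-C aldehyde (key-step precursor) | O=CCCC[C@H]2[C@@](/C=C/C(=O)C4=CC(=O)OC4)(C)CC[C@H]3C(C)(C)CCC[C@]23C | intermediate
18 | tricyclic aldehyde (key-step product) | O=C(C[C@@H]2[C@@H](C=O)CC[C@H]1[C@@]2(C)CC[C@H]2C(C)(C)CCC[C@]12C)C1=CC(=O)OC1 | intermediate
19 | silyloxyfuran (not isolated) | O=C(C[C@@H]2[C@@H](C=O)CC[C@H]1[C@@]2(C)CC[C@H]2C(C)(C)CCC[C@]12C)c1coc(O[Si](C)(C)C(C)(C)C)c1 | intermediate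
20 | silyl ether of the ring-D aldol adduct (not isolated; C16, C19 epimers) | O=C1C[C@@H]2[C@@H](C(O[Si](C)(C)C(C)(C)C)C3OC(=O)C=C31)CC[C@H]1[C@@]2(C)CC[C@H]2C(C)(C)CCC[C@]12C | intermediate
21 | pentacyclic dienone | O=C1C[C@@H]2[C@@H](C=C3OC(=O)C=C31)CC[C@H]1[C@@]2(C)CC[C@H]2C(C)(C)CCC[C@]12C | intermediate
22 | allylic alcohol (17R) | O[C@@H]1C[C@@H]2[C@@H](C=C3OC(=O)C=C31)CC[C@H]1[C@@]2(C)CC[C@H]2C(C)(C)CCC[C@]12C | intermediate
23 | CNP0193439.1 | CC(=O)O[C@@H]1C[C@@H]2[C@@H](C=C3OC(=O)C=C31)CC[C@H]1[C@@]2(C)CC[C@H]2C(C)(C)CCC[C@]12C | target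

**Step count**
Total: 17 steps. Longest linear sequence: 15 steps (steps 1–9 and 12–17).

**Steps most likely to fail**

1. Step 14. The attack at C14, which sits next to quaternary C8, may be slow, so that reversible amine addition to the acylbutenolide or its γ-deprotonation consumes the substrate first, or the enone may be attacked on the wrong face of C14. The fallback closes ring C before the butenolide is present, by an anionic Michael addition to the enoate.
 - It sets out from enoate 10: aqueous HCl in THF should unmask the aldehyde enoate F1, and cyclohexylamine with MgSO4 should give the N-cyclohexylimine F2.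
 - LiN(i-Pr)2 in THF (−78 → 0 °C) should generate the 1-azaallyl anion, which adds 6-exo to the enoate to give the ring-C-closed imine ester F3.
 - Work-up with aqueous oxalic acid should hydrolyse it to the trans aldehyde ester F4, with C13 equilibrated to the equatorial epimer.
 - Ethylene glycol and PPTS should protect it as the dioxolane ester F5, and LiOH should give the dioxolane acid F6.
 - The chloroenamine, then stannane 14 with PdCl2(PPh3)2 and CuI, should give the dioxolane ketone F8 through the acid chloride F7.
 - Aqueous HCl in THF then returns to aldehyde 18.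

2. Step 15. Silylation may go to the ketone or aldehyde enol instead of the butenolide, or the seven-membered closure may lose to intermolecular aldol reaction. The fallback replaces the free, enolisable aldehyde by an oxocarbenium ion.
 - It sets out from 18: HC(OMe)3 and PPTS in MeOH should give the dimethyl acetal F9.
 - TMSOTf and i-Pr2NEt in CH2Cl2 at −78 °C should form the trimethylsilyloxyfuran F10 and ionise the acetal, and vinylogous Mukaiyama addition should give the methoxy adduct F11.
 - DBU should then eliminate methanol and return to dienone 21.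

3. Step 6. Capture of the congested C8 radical by the acrylate may lose to its reduction or disproportionation, or the hindered alcohol may resist conversion into the oxalate. The fallback generates the same radical by hydrogen-atom transfer to an alkene.
 - It sets out from alcohol 4: SOCl2 and pyridine at −78 °C should give mainly the exocyclic alkene F12, with some of the ring alkene F13.
 - Fe(acac)3, PhSiH3 and methyl acrylate in EtOH/ethylene glycol at 60 °C (metal-hydride hydrogen-atom-transfer Giese addition) should convert both isomers through the same C8 radical, with the same facial preference, into ester 7.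

**Further compounds**
F1 | step 14 | aldehyde enoate | O=CCCC[C@H]2[C@@](/C=C/C(=O)OC)(C)CC[C@H]3C(C)(C)CCC[C@]23C
F2 | step 14 | N-cyclohexylimine of F1 | C1CCCCC1N=CCCC[C@H]2[C@@](/C=C/C(=O)OC)(C)CC[C@H]3C(C)(C)CCC[C@]23C
F3 | step 14 | ring-C-closed imine ester | COC(=O)C[C@@H]2[C@@H](C=NC4CCCCC4)CC[C@H]1[C@@]2(C)CC[C@H]2C(C)(C)CCC[C@]12C
F4 | step 14 | tricyclic aldehyde ester | COC(=O)C[C@@H]2[C@@H](C=O)CC[C@H]1[C@@]2(C)CC[C@H]2C(C)(C)CCC[C@]12C
F5 | step 14 | dioxolane ester | COC(=O)C[C@@H]2[C@@H](C3OCCO3)CC[C@H]1[C@@]2(C)CC[C@H]2C(C)(C)CCC[C@]12C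
F6 | step 14 | dioxolane acid | OC(=O)C[C@@H]2[C@@H](C3OCCO3)CC[C@H]1[C@@]2(C)CC[C@H]2C(C)(C)CCC[C@]12C
F7 | step 14 | dioxolane acid chloride | ClC(=O)C[C@@H]2[C@@H](C3OCCO3)CC[C@H]1[C@@]2(C)CC[C@H]2C(C)(C)CCC[C@]12C
F8 | step 14 | dioxolane butenolidyl ketone | O=C(C[C@@H]2[C@@H](C3OCCO3)CC[C@H]1[C@@]2(C)CC[C@H]2C(C)(C)CCC[C@]12C)C1=CC(=O)OC1
F9 | step 15 | dimethyl acetal of 18 | O=C(C[C@@H]2[C@@H](C(OC)OC)CC[C@H]1[C@@]2(C)CC[C@H]2C(C)(C)CCC[C@]12C)C1=CC(=O)OC1
F10 | step 15 | trimethylsilyloxyfuran of F9 | O=C(C[C@@H]2[C@@H](C(OC)OC)CC[C@H]1[C@@]2(C)CC[C@H]2C(C)(C)CCC[C@]12C)c1coc(O[Si](C)(C)C)c1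
F11 | step 15 | ring-D methoxy adduct | O=C1C[C@@H]2[C@@H](C(OC)C3OC(=O)C=C31)CC[C@H]1[C@@]2(C)CC[C@H]2C(C)(C)CCC[C@]12C
F12 | step 6 | exocyclic C8 methylene acetal | C1(OCCO1)CCC[C@H]2C(=C)CC[C@H]3C(C)(C)CCC[C@]23C
F13 | step 6 | C7=C8 ring alkene acetal | C1(OCCO1)CCC[C@H]2C(C)=CC[C@H]3C(C)(C)CCC[C@]23C
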